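## Analysis of the target

Target 26 is a 21-membered macrocycle. Two benzene rings are joined once by an ether oxygen and once by an unbranched chain of fourteen methylene groups, and each ring is bridged meta. Ring A is a 1,3,5-trisubstituted resorcinol unit: C1 carries OH, C3 the chain, C5 the ether oxygen. Ring B is a hydroquinone: C1 carries the ether oxygen, C2 an OH flanked by that oxygen and the chain at C3, and C5 the second OH. There is no stereocentre, and the loop is too wide to hold a stable planar-chiral conformation, so no stereocontrol is needed. The sensitive part is ring B, a trioxygenated arene that, once free, is a hydroquinone open to air oxidation; its two hydroxyls are therefore unmasked last. The difficulty lies in telling four phenolic oxygens apart, in making a diaryl ether that has no activating group for SNAr on either ring, and in closing a large ring. The strategy rests on ring A: its two oxygens are differentiated (one ether, one free OH), and two hydrogens lower in oxidation level it is a 3-aryloxy-5-alkylcyclohex-2-enone. That enone derives from a symmetric 5-alkylcyclohexane-1,3-dione, in which the future C5–O bond is a vinylogous ester bond and the future C1–OH is a carbonyl.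

## Retrosynthetic reasoning

**26 to 25.** The two O–CH3 bonds on ring B are cut last. Methyl ethers protect the hydroquinone from oxidation throughout, and one Lewis-acid step removes both without touching the diaryl ether.

**25 to 21.** Ring A is taken back to the cyclohexenone level by adding two hydrogens at ring A C2 and C3 (C6 and C5 of the enone). The forward step is a dehydrogenation driven by aromatisation. This turns the unactivated aryl–O bond at ring A C5 into the C3–O bond of a vinylogous ester, which can be made by acyl-type substitution.

**21 to 20.** The vinylogous ester C–O bond is cut. It is the only heteroatom link in the macrocycle, so one disconnection both opens the ring and removes the diaryl ether problem. The forward step needs the ring B C1 phenoxide to displace chloride from a 3-chlorocyclohex-2-enone at high dilution, with attack through oxygen.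

**20 to 19 to 18.** The ring B C1 phenol of 20 is masked as the benzyl ether in 19. The C–Cl bond of 19 goes back to the enol C–O of dione 18. Because 18 is symmetric, chlorination of either oxygen gives the same chloroenone, so the two ring A oxygens are differentiated without any selectivity problem. Benzyl is chosen because it survives base, hot dilute acid and the chlorinating agent, and can be removed by a Lewis acid without ever generating a phenoxide next to the chloroenone.

**18 to 14 and 15, then 14 to 12 and 13.** The dione ring is cut at the two bonds made by a Michael–Claisen annulation of enone 14 with malonate 15. The enone C=C is cut to aldehyde 12 and ylide 13. The aldehyde carbon becomes the chain-bearing ring carbon, which fixes the chain length at fourteen methylenes.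

**12 to 11 to 3 and 9; 3 to 1.** The aldehyde comes from ester 11. The aryl–CH2 bond of 11 is cut to aryl bromide 9 and the ω-bromo ester 3, joined forward by an sp2–sp3 cross-coupling. Bromo ester 3 is the ring-opened form of the fifteen-carbon lactone 1, which supplies the whole chain with both ends differentiated.

**9 to 8 to 5 to 4.** The benzyl ether 9 comes from phenol 8, and 8 from the symmetric dibromide 5 by exchanging one of two equivalent bromines for hydroxyl. Dibromide 5 is the methyl ether of phenol 4, which already has the central oxygen flanked by two equivalent halogens and the para oxygen in place.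

## Alternatives that were turned down

**Alternative 1:** The C–OH bonds at ring A C1 and ring B C5 are removed, leaving the unfunctionalised macrocycle A1, whose two rings are equivalent by symmetry. Forward, a sterically controlled iridium-catalysed C–H borylation would hit the one position on each ring that is meta to both substituents, and peroxide oxidation would give the symmetric diphenol A2.
- For: it is very short, the meta selectivity on 1,3-disubstituted arenes is dependable, and the symmetry guarantees one product.
- Against: A2 lacks the ring B C2 hydroxyl. That position lies between the ether oxygen and the chain, is the most hindered C–H in the molecule, and cannot be reached by steric borylation. Installing it would need a para-oxidation of one of two equivalent phenol rings, which is statistical at best and competes with ortho-oxidation because the para site is doubly flanked. A1 itself also still needs a diaryl ether macrocyclisation between two unactivated rings.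
- Comparison: up to A2 this route is stronger on step economy. The chosen route instead has all four oxygens present and differentiated from the start, so no late C–H oxidation is needed.

**Alternative 2:** Ring A is cut across two ring bonds into the cyclobutenone A3 (fragment 1) and the aryl ethynyl ether A4 (fragment 2), each with an oct-7-enyl arm. Forward, heating opens A3 to a vinylketene, which adds [2+2] to the ynol ether; 4π opening, 6π closure and tautomerisation give the diaryl ether A5 with the ring A pattern set by mechanism and its C1 OH free. Ring-closing metathesis of the two arms, hydrogenation and demethylation would follow.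
- For: it is convergent, the ring A regiochemistry is guaranteed, and no oxidation-level adjustment is needed. The metathesis closure is reversible and self-correcting, which is a real advantage over a kinetic ring closure.
- Against: A4 is the ethynyl ether of a hindered, electron-rich phenol. It takes several steps to make, is thermally fragile, and as an aryloxyalkyne is a weaker ketene partner than an alkoxyalkyne. A3 needs its own multi-step synthesis. After the key step, three more operations remain, so the uncertainty is spread over two steps (benzannulation and metathesis).
- Comparison: the chosen route is not safer at the macrocyclisation itself. It offers commodity inputs (a lactone, a malonate, a simple ylide) and forms the ether and the ring in one step.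

**Alternative 3:** Ring B is cut at C1–C2, C2–C3 and C4–C5, with C2 coming from a carbonyl ligand. The precursor is the tethered chromium carbene complex A6, a β-aryloxyvinyl(methoxy)carbene carrying a terminal alkyne at the end of the chain. Forward, heating at high dilution would insert the alkyne and CO and give macrocycle A7, with ring B C2 OH free, C5 as the methyl ether, and the large ring closed in the same step.
- For: one step builds the fully substituted ring B, differentiates its two oxygens by mechanism and closes the macrocycle. On oxygen differentiation it is stronger than the chosen route.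
- Against: it needs stoichiometric chromium. A6 is a donor-stabilised and therefore sluggish carbene, made by conjugate addition of the ring A phenol to an alkynylcarbene complex. The alkyne insertion across a long tether can lose its regiochemical preference or give oligomers, and cyclobutenone, furan and indene channels compete. The complex must survive prolonged heating at high dilution. A7 is released from its Cr(CO)3 complex by oxidation, which threatens the electron-rich hydroquinone monoether.
- Comparison: the chosen route gets the same oxygen differentiation cheaply from the symmetric dibromophenol 4 and uses only a carbonate base in its key step.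

Key step: step 11

Remark: the chain-bearing carbon of the cyclohexenone in 19, 20 and 21 is a stereocentre. These compounds are carried as racemates, and the centre disappears when ring A is aromatised. Compound 4 is treated as purchasable; it is otherwise one dibromination step from 4-methoxyphenol.

## Route

Step 1
Reactants: 1 pentadecanolide
Product: 3 methyl 15-bromopentadecanoate, via 15-bromopentadecanoic acid 2 (not isolated)
Conditions: HBr (33% in AcOH), H2SO4 (cat.), 80 °C; concentrate; then MeOH, reflux
Reagents that add atoms: hydrogen bromide, Br; methanol, CO
Why: Acidolysis of the lactone (bromide attacks the protonated O–CH2 carbon by SN2) should give the ω-bromo acid, and Fischer esterification with the residual acid should give the methyl ester.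

Step 2
Reactants: 4 2,6-dibromo-4-methoxyphenol
Product: 5 1,3-dibromo-2,5-dimethoxybenzene
Conditions: MeI, K2CO3, acetone, reflux
Reagents that add atoms: iodomethane, CI
Why: Williamson O-methylation; the two ortho bromines make the phenol acidic, and SN2 at the methyl group is not hindered.

Step 3
Reactants: 5 1,3-dibromo-2,5-dimethoxybenzene
Product: 8 3-bromo-2,5-dimethoxyphenol, via (3-bromo-2,5-dimethoxyphenyl)lithium 6 (not isolated), via dimethyl (3-bromo-2,5-dimethoxyphenyl)boronate 7 (not isolated)
Conditions: n-BuLi (1.0 equiv), THF, −78 °C; B(OMe)3, −78 °C → rt; AcOH, 30% H2O2, 0 °C → rt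
Reagents that add atoms: hydrogen peroxide, OO
Why: Bromine–lithium exchange at one of two equivalent C–Br bonds (a second exchange would give a dianion and should not compete with one equivalent at −78 °C), borylation, and oxidative aryl migration from boron to oxygen should give the phenol and desymmetrise the ring.

Step 4
Reactants: 8 3-bromo-2,5-dimethoxyphenol
Product: 9 1-(benzyloxy)-3-bromo-2,5-dimethoxybenzene
Conditions: BnBr, K2CO3, DMF, rt
Reagents that add atoms: benzyl bromide, BrCc1ccccc1
Why: Williamson benzylation; benzyl should survive the organozinc, hydride, methoxide, hydroxide, hot dilute acid and (COCl)2 of steps 5 to 9 and can later be removed without base.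

Step 5
Reactants: 3 methyl 15-bromopentadecanoate; 9 1-(benzyloxy)-3-bromo-2,5-dimethoxybenzene
Product: 11 methyl 15-[3-(benzyloxy)-2,5-dimethoxyphenyl]pentadecanoate, via (15-methoxy-15-oxopentadecyl)zinc bromide 10 (not isolated)
Conditions: 3, Zn, I2 (cat.), DMA, 80 °C; then 9, Pd(OAc)2 (2 mol %), SPhos (2-dicyclohexylphosphino-2′,6′-dimethoxybiphenyl, 4 mol %), THF, 50 °C
Reagents that add atoms: none
Why: Negishi sp2–sp3 coupling; zinc insertion into the primary bromide tolerates the ester, and zerovalent palladium with a bulky dialkylbiarylphosphine should add to the electron-rich, ortho-substituted bromide and undergo reductive elimination faster than β-hydride elimination.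

Step 6
Reactants: 11 methyl 15-[3-(benzyloxy)-2,5-dimethoxyphenyl]pentadecanoate
Product: 12 15-[3-(benzyloxy)-2,5-dimethoxyphenyl]pentadecanal
Conditions: i-Bu2AlH (1.1 equiv), CH2Cl2, −78 °C; aq. KNaC4H4O6
Reagents that add atoms: none
Why: Partial reduction of the methyl ester; the aluminium hemiacetal formed at −78 °C should persist until aqueous work-up releases the aldehyde, and the ethers are inert.

Step 7
Reactants: 12 15-[3-(benzyloxy)-2,5-dimethoxyphenyl]pentadecanal; 13 1-(triphenylphosphoranylidene)propan-2-one
Product: 14 (E)-18-[3-(benzyloxy)-2,5-dimethoxyphenyl]octadec-3-en-2-one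
Conditions: toluene, 80 °C
Reagents that add atoms: none
Why: Wittig olefination with a ketone-stabilised ylide, which should react only with the aldehyde and give the (E)-enone; the geometry has no consequence later.

Step 8
Reactants: 14 (E)-18-[3-(benzyloxy)-2,5-dimethoxyphenyl]octadec-3-en-2-one; 15 dimethyl malonate
Product: 18 5-{14-[3-(benzyloxy)-2,5-dimethoxyphenyl]tetradecyl}cyclohexane-1,3-dione, via cyclic keto ester 16 (not isolated), via keto acid 17 (not isolated)
Conditions: NaOMe, MeOH–THF, reflux; 2 M aq. NaOH, reflux; aq. HCl to pH 2, 70 °C
Reagents that add atoms: none
Why: Michael addition of sodiomalonate to the enone and intramolecular Claisen condensation of the methyl ketone enolate onto one ester should give the cyclic diketo ester as its stabilised enolate; saponification, acidification and warming should decarboxylate the β-keto acid to the symmetric dione, which has no stereocentre.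

Step 9
Reactants: 18 5-{14-[3-(benzyloxy)-2,5-dimethoxyphenyl]tetradecyl}cyclohexane-1,3-dione
Product: 19 racemic 5-{14-[3-(benzyloxy)-2,5-dimethoxyphenyl]tetradecyl}-3-chlorocyclohex-2-en-1-one
Conditions: (COCl)2 (1.2 equiv), DMF (cat.), CH2Cl2, 0 °C → rt
Reagents that add atoms: oxalyl chloride, O=C(Cl)C(=O)Cl
Why: Conversion of a vinylogous acid to a vinylogous acid chloride: the enol is O-acylated, chloride adds to the β-carbon, and the chlorooxalate leaves as CO, CO2 and chloride; because the dione is symmetric, either oxygen gives the same racemic chloroenone.

Step 10
Reactants: 19 racemic 5-{14-[3-(benzyloxy)-2,5-dimethoxyphenyl]tetradecyl}-3-chlorocyclohex-2-en-1-one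
Product: 20 racemic 3-chloro-5-[14-(3-hydroxy-2,5-dimethoxyphenyl)tetradecyl]cyclohex-2-en-1-one
Conditions: BCl3 (2.5 equiv), C6HMe5 (3 equiv), CH2Cl2, −78 °C; cold aq. NaHCO3
Reagents that add atoms: none
Why: Lewis-acid debenzylation: BCl3 coordinates the benzyl ether oxygen and the benzyl cation is trapped by pentamethylbenzene (Friedel–Crafts), while at −78 °C the aryl methyl ethers and the chloroenone should be left alone; the phenol is released on near-neutral work-up, so no phenoxide meets the chloroenone before the dilution step.

Step 11
Reactants: 20 racemic 3-chloro-5-[14-(3-hydroxy-2,5-dimethoxyphenyl)tetradecyl]cyclohex-2-en-1-one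
Product: 21 racemic macrocyclic 3-aryloxycyclohex-2-en-1-one (enone C3 bonded to the ring B C1 oxygen; enone C5 joined through fourteen CH2 to ring B C3; ring B 2,5-dimethoxy)
Conditions: Cs2CO3 (3 equiv), 4 Å MS, MeCN, 70 °C, syringe-pump addition of 20 over 16 h (final 1 mM)
Reagents that add atoms: none
Why: Cs2CO3 deprotonates the ring B C1 phenol, the phenoxide adds to the β-carbon (C3) of the chloroenone to give an enolate carrying chlorine and aryloxy on one sp3 carbon, and that enolate expels chloride (addition–elimination, a vinylogous acyl substitution), so the future ring A C5–O bond forms as a vinylogous ester. The closest known reaction is the intermolecular condensation of phenols with 3-chlorocyclohex-2-enones under carbonate bases, and the ring-closing use parallels phenoxide SNAr macrocyclisations. The 21-membered ring closes by a 21-exo-trig addition (enone C2 stays outside the new ring) and should be free of transannular strain. No stereocentre is formed; the existing one at the chain-bearing carbon stays racemic and is removed in step 12. Attack through oxygen is favoured by the hard, acyl-like electrophile, by the loosely paired caesium phenoxide in MeCN, and by the loss of aromaticity that attack through carbon would cost. Cyclisation over oligomerisation is secured by slow addition, which keeps the stationary concentration of open phenoxide far below the effective molarity of ring closure. Carbonate is too weak to enolise the chloroenone appreciably, and the molecular sieves keep water from hydrolysing it back to the dione.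

Step 12
Reactants: 21 racemic macrocyclic 3-aryloxycyclohex-2-en-1-one
Product: 25 macrocyclic diaryl ether with free ring A C1 phenol and ring B 2,5-dimethoxy, via α′-phenylselanyl ketone 22 (not isolated), via selenoxide 23 (not isolated), via 4H-cyclohexadienone 24 (not isolated)
Conditions: LiN(i-Pr)2 (1.2 equiv), THF, −78 °C; PhSeCl, −78 °C; aq. NH4Cl; then 30% H2O2, pyridine, CH2Cl2, 0 °C → rt
Reagents that add atoms: none
Why: Kinetic deprotonation of the vinylogous ester should occur at the α′ carbon (enone C6, ring A C2), and the enolate should be selenenylated trans to the chain on the neighbouring carbon; oxidation to the selenoxide and syn-elimination towards that carbon (its hydrogen is cis to selenium) give the cross-conjugated dienone, the keto tautomer of the phenol, which enolises at once. This is the selenoxide dehydrogenation of an enone to a phenol, and no leaving group is placed on the ether carbon.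

Step 13
Reactants: 25 macrocyclic diaryl ether with free ring A C1 phenol and ring B 2,5-dimethoxy
Product: 26 target CNP0393720.0
Conditions: BBr3 (6 equiv), CH2Cl2, −78 °C → rt; H2O, aq. Na2S2O4 wash, under Ar
Reagents that add atoms: none
Why: Lewis-acid cleavage of aryl methyl ethers: BBr3 complexes each methoxy oxygen and bromide attacks the methyl group by SN2; the diaryl ether has no sp3 carbon to attack and should survive, and the dithionite wash under argon protects the hydroquinone from air.

## Compound list

1 | pentadecanolide (oxacyclohexadecan-2-one) | O=C1CCCCCCCCCCCCCCO1 | starting material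
2 | 15-bromopentadecanoic acid | OC(=O)CCCCCCCCCCCCCCBr | intermediate (not isolated)
3 | methyl 15-bromopentadecanoate | COC(=O)CCCCCCCCCCCCCCBr | intermediate
4 | 2,6-dibromo-4-methoxyphenol | COc1cc(Br)c(O)c(Br)c1 | starting material
5 | 1,3-dibromo-2,5-dimethoxybenzene | COc1cc(Br)c(OC)c(Br)c1 | intermediate
6 | (3-bromo-2,5-dimethoxyphenyl)lithium | [Li]c1cc(OC)cc(Br)c1OC | intermediate (not isolated)
7 | dimethyl (3-bromo-2,5-dimethoxyphenyl)boronate | COB(OC)c1cc(OC)cc(Br)c1OC | intermediate (not isolated)
8 | 3-bromo-2,5-dimethoxyphenol | Oc1cc(OC)cc(Br)c1OC | intermediate
9 | 1-(benzyloxy)-3-bromo-2,5-dimethoxybenzene | Brc1cc(OC)cc(OCc2ccccc2)c1OC | intermediate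
10 | (15-methoxy-15-oxopentadecyl)zinc bromide | COC(=O)CCCCCCCCCCCCCC[Zn]Br | intermediate (not isolated)
11 | methyl 15-[3-(benzyloxy)-2,5-dimethoxyphenyl]pentadecanoate | COC(=O)CCCCCCCCCCCCCCc1cc(OC)cc(OCc2ccccc2)c1OC | intermediate
12 | 15-[3-(benzyloxy)-2,5-dimethoxyphenyl]pentadecanal | O=CCCCCCCCCCCCCCCc1cc(OC)cc(OCc2ccccc2)c1OC | intermediate
13 | 1-(triphenylphosphoranylidene)propan-2-one | CC(=O)C=P(c1ccccc1)(c1ccccc1)c1ccccc1 | starting material
14 | (E)-18-[3-(benzyloxy)-2,5-dimethoxyphenyl]octadec-3-en-2-one | CC(=O)/C=C/CCCCCCCCCCCCCCc1cc(OC)cc(OCc2ccccc2)c1OC | intermediate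
15 | dimethyl malonate | COC(=O)CC(=O)OC | starting material
16 | methyl 6-{14-[3-(benzyloxy)-2,5-dimethoxyphenyl]tetradecyl}-2,4-dioxocyclohexane-1-carboxylate (racemic, formed as its sodium enolate) | COC(=O)C1C(CCCCCCCCCCCCCCc2cc(OC)cc(OCc3ccccc3)c2OC)CC(=O)CC1=O | intermediate (not isolated)
17 | 6-{14-[3-(benzyloxy)-2,5-dimethoxyphenyl]tetradecyl}-2,4-dioxocyclohexane-1-carboxylic acid (racemic) | OC(=O)C1C(CCCCCCCCCCCCCCc2cc(OC)cc(OCc3ccccc3)c2OC)CC(=O)CC1=O | intermediate (not isolated)
18 | 5-{14-[3-(benzyloxy)-2,5-dimethoxyphenyl]tetradecyl}cyclohexane-1,3-dione | O=C1CC(CCCCCCCCCCCCCCc2cc(OC)cc(OCc3ccccc3)c2OC)CC(=O)C1 | intermediate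
19 | racemic 5-{14-[3-(benzyloxy)-2,5-dimethoxyphenyl]tetradecyl}-3-chlorocyclohex-2-en-1-one | O=C1C=C(Cl)CC(CCCCCCCCCCCCCCc2cc(OC)cc(OCc3ccccc3)c2OC)C1 | intermediate
20 | racemic 3-chloro-5-[14-(3-hydroxy-2,5-dimethoxyphenyl)tetradecyl]cyclohex-2-en-1-one | Oc1cc(OC)cc(CCCCCCCCCCCCCCC2CC(Cl)=CC(=O)C2)c1OC | intermediate
21 | racemic macrocyclic 3-aryloxycyclohex-2-en-1-one (21-membered ring) | O=C1C=C2CC(C1)CCCCCCCCCCCCCCc1cc(OC)cc(O2)c1OC | intermediate
22 | α′-phenylselanyl derivative of 21 (racemic, selenium expected trans to the chain) | O=C1C=C2CC(C1[Se]c3ccccc3)CCCCCCCCCCCCCCc3cc(OC)cc(O2)c3OC | intermediate (not isolated)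
23 | selenoxide of 22 | O=C1C=C2CC(C1[Se](=O)c3ccccc3)CCCCCCCCCCCCCCc3cc(OC)cc(O2)c3OC | intermediate (not isolated)
24 | macrocyclic 3-aryloxy-5-alkylcyclohexa-2,5-dien-1-one (4H keto tautomer of 25) | O=C1C=C2CC(=C1)CCCCCCCCCCCCCCc1cc(OC)cc(O2)c1OC | intermediate (not isolated)
25 | macrocyclic diaryl ether, ring A C1 OH free, ring B 2,5-dimethoxy | Oc1cc2cc(c1)Oc1cc(OC)cc(c1OC)CCCCCCCCCCCCCC2 | intermediate
26 | CNP0393720.0 (macrocyclic diaryl ether triol) | Oc1cc2cc(c1)Oc1cc(O)cc(c1O)CCCCCCCCCCCCCC2 | target

## Step count and least certain steps

Total step count: 13. Longest linear sequence: 12 steps (from 4 through steps 2 to 13); the branch from 1 adds step 1 and joins at step 5.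

**Step 11 (key step).** The most likely failure is intermolecular substitution outrunning ring closure, because a strain-free 21-membered ring has a low effective molarity; linear and cyclic oligomers would then form. Hydrolysis of the chloroenone by traces of water and attack of the phenoxide through carbon are further risks. The fallback aromatises ring A first and closes the diaryl ether by copper-catalysed Ullmann coupling. That closure has the same entropic demand, but it uses an aryl bromide that cannot hydrolyse and tolerates long, hot, slow additions. It sets out from 18. Ph3PBr2 and Et3N in MeCN should give racemic 5-{14-[3-(benzyloxy)-2,5-dimethoxyphenyl]tetradecyl}-3-bromocyclohex-2-en-1-one F1. Enolate selenenylation and selenoxide elimination as in step 12 should give 3-{14-[3-(benzyloxy)-2,5-dimethoxyphenyl]tetradecyl}-5-bromophenol F2. Methylation with MeI and K2CO3 gives 1-(benzyloxy)-3-[14-(3-bromo-5-methoxyphenyl)tetradecyl]-2,5-dimethoxybenzene F3. BCl3 and pentamethylbenzene at −78 °C free the ring B phenol, 3-[14-(3-bromo-5-methoxyphenyl)tetradecyl]-2,5-dimethoxyphenol F4. CuI, N,N-dimethylglycine and Cs2CO3 in dioxane at 100 °C under slow addition should close the ring to the macrocyclic trimethyl ether F5. BBr3 then cleaves all three methyl ethers, and the sequence comes back to the route at the target 26.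

**Step 12.** The product is an electron-rich phenol beside a trioxygenated ring, and both may be oxidised by the peroxide and the selenium by-products. Proton exchange between enolate and selenide may also cause double selenenylation. The fallback is a Saegusa–Ito dehydrogenation, which uses no peroxide and no selenium. It sets out from 21. LiN(i-Pr)2 and Me3SiCl at −78 °C should give the cross-conjugated trimethylsilyl dienol ether F6, and Pd(OAc)2 (1 equiv) in MeCN at rt should convert it through 24 into 25, where the route is rejoined.

**Step 10.** The Lewis acid may damage the chloroenone (exchange at the β-carbon and hydrolysis to the dione on quench), or the boron chelate may cost the methyl ether next to the new phenol. The fallback removes the benzyl group before the chlorine is introduced and chlorinates under neutral conditions. It sets out from 18. H2 and Pd/C in EtOAc should give 5-[14-(3-hydroxy-2,5-dimethoxyphenyl)tetradecyl]cyclohexane-1,3-dione F7. Ph3P and CCl4 in MeCN should then convert the enol into the chloroenone, while the phenol forms at most an aryloxyphosphonium salt that hydrolyses on work-up. This comes back to the route at 20.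

**Step 5.** Zinc insertion into the long-chain bromide may be sluggish, or oxidative addition to the electron-rich, ortho-substituted aryl bromide may be slow enough for protodezincation and homocoupling to take over. The fallback makes the aryl–chain bond by acylation rather than cross-coupling and bypasses steps 1, 5 and 6. It sets out from 9. Bromine–lithium exchange with n-BuLi at −78 °C and inverse addition to pentadecanolide 1 should give 1-[3-(benzyloxy)-2,5-dimethoxyphenyl]-15-hydroxypentadecan-1-one F8. Ionic hydrogenation of the electron-rich aryl ketone with Et3SiH and CF3CO2H, followed by K2CO3 in MeOH to cleave any trifluoroacetate, should give 15-[3-(benzyloxy)-2,5-dimethoxyphenyl]pentadecan-1-ol F9. Dess–Martin oxidation then gives 12, where the route is rejoined.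

## Further compounds

F1 | step 11 | racemic 5-{14-[3-(benzyloxy)-2,5-dimethoxyphenyl]tetradecyl}-3-bromocyclohex-2-en-1-one | O=C1C=C(Br)CC(CCCCCCCCCCCCCCc2cc(OC)cc(OCc3ccccc3)c2OC)C1
F2 | step 11 | 3-{14-[3-(benzyloxy)-2,5-dimethoxyphenyl]tetradecyl}-5-bromophenol | Oc1cc(Br)cc(CCCCCCCCCCCCCCc2cc(OC)cc(OCc3ccccc3)c2OC)c1
F3 | step 11 | 1-(benzyloxy)-3-[14-(3-bromo-5-methoxyphenyl)tetradecyl]-2,5-dimethoxybenzene | COc1cc(Br)cc(CCCCCCCCCCCCCCc2cc(OC)cc(OCc3ccccc3)c2OC)c1
F4 | step 11 | 3-[14-(3-bromo-5-methoxyphenyl)tetradecyl]-2,5-dimethoxyphenol | COc1cc(Br)cc(CCCCCCCCCCCCCCc2cc(OC)cc(O)c2OC)c1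
F5 | step 11 | macrocyclic diaryl ether with ring A C1 methoxy and ring B 2,5-dimethoxy (trimethyl ether of 26) | COc1cc2cc(c1)Oc1cc(OC)cc(c1OC)CCCCCCCCCCCCCC2
F6 | step 12 | racemic macrocyclic 3-aryloxy-1-(trimethylsilyloxy)cyclohexa-1,3-diene (silyl dienol ether of 21) | C[Si](C)(C)OC1=CC(CCCCCCCCCCCCCCc2cc(OC)cc(O3)c2OC)CC3=C1
F7 | step 10 | 5-[14-(3-hydroxy-2,5-dimethoxyphenyl)tetradecyl]cyclohexane-1,3-dione | O=C1CC(CCCCCCCCCCCCCCc2cc(OC)cc(O)c2OC)CC(=O)C1
F8 | step 5 | 1-[3-(benzyloxy)-2,5-dimethoxyphenyl]-15-hydroxypentadecan-1-one | OCCCCCCCCCCCCCCC(=O)c1cc(OC)cc(OCc2ccccc2)c1OC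
F9 | step 5 | 15-[3-(benzyloxy)-2,5-dimethoxyphenyl]pentadecan-1-ol | OCCCCCCCCCCCCCCCc1cc(OC)cc(OCc2ccccc2)c1OC
A1 | alternative 1 | unsubstituted 21-membered macrocyclic diaryl ether (both rings bridged 1,3 by O and fourteen CH2) | c1cc2cc(c1)Oc1cccc(c1)CCCCCCCCCCCCCC2
A2 | alternative 1 | symmetric macrocyclic diphenol (OH at ring A C1 and ring B C5) | Oc1cc2cc(c1)Oc1cc(O)cc(c1)CCCCCCCCCCCCCC2
A3 | alternative 2 | 3-(oct-7-en-1-yl)cyclobut-2-en-1-one | O=C1C=C(CCCCCCC=C)C1
A4 | alternative 2 | 1-(ethynyloxy)-2,5-dimethoxy-3-(oct-7-en-1-yl)benzene | C#COc1cc(OC)cc(CCCCCCC=C)c1OC
A5 | alternative 2 | 3-[2,5-dimethoxy-3-(oct-7-en-1-yl)phenoxy]-5-(oct-7-en-1-yl)phenol | Oc1cc(CCCCCCC=C)cc(c1)Oc1cc(OC)cc(CCCCCCC=C)c1OC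
A6 | alternative 3 | pentacarbonyl{(E)-3-[3-(hexadec-15-yn-1-yl)-5-methoxyphenoxy]-1-methoxyprop-2-en-1-ylidene}chromium | COC(=[Cr](=C=O)(=C=O)(=C=O)(=C=O)=C=O)/C=C/Oc1cc(OC)cc(CCCCCCCCCCCCCCC#C)c1
A7 | alternative 3 | macrocyclic diaryl ether with ring B C2 OH free, ring B C5 methoxy and ring A C1 methoxy | COc1cc2cc(c1)Oc1cc(OC)cc(c1O)CCCCCCCCCCCCCC2
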